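**Assumption:** ring carbons are labelled C1–C14 in the order of the target SMILES (C1 = CH bearing the acrylic acid, C4/C8/C12 = C–Me carbons, C13 = CH–OAc). With that labelling the target is (1R,4R,5S,8R,9S,12S,13R), with a 2,5-cis THF (C5–O–C8). The route is a design proposal; none of it has been run.

## Retrosynthetic overview
1. Endgame: acrylic acid from the isopropenyl group (SeO2, then Pinnick); C13 acetate; C12 carbinol from OH-directed epoxidation and hydride opening of a macrocyclic (E)-allylic alcohol.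
2. Macrocycle (second ring formed): Nozaki–Hiyama–Kishi closure of C12–C13 between an (E)-vinyl iodide and the limonene-derived aldehyde; C13 fixed by oxidation/CBS reduction.
3. THF (first ring formed): Payne rearrangement / 5-exo epoxide-opening cascade of an acyclic 4,5:8,9-bis-epoxide (Shi + Sharpless). The terminal 9,10-epoxide it releases accepts propynyl (C11, C12, C12-Me).
4. Chain: B-alkyl Suzuki (C5–C6) between a C6–C10 dienol and the (E)-vinyl iodide made from (R)-limonene (selective ozonolysis, ketone → alkyne, Zr-carboalumination). C1 comes from limonene.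

## Route

**Step 1**
Reactants: 1, (R)-(+)-limonene
Product: 2, (5R)-7,7-dimethoxy-5-(prop-1-en-2-yl)heptan-2-one
Conditions: O3 (1 equiv, Sudan Red end-point), CH2Cl2/MeOH, −78 °C; p-TsOH, rt; NaHCO3, Me2S
Reagents that add atoms: ozone, [O-][O+]=O; methanol, CO
Why: Chemoselective ozonolysis of the electron-richer trisubstituted ring alkene with Schreiber-type work-up gives the methyl ketone and the aldehyde masked as its dimethyl acetal; C1 (R) is carried over from limonene.

**Step 2**
Reactants: 2
Product: 3, (5R)-7,7-dimethoxy-5-(prop-1-en-2-yl)hept-1-yne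
Conditions: LDA, THF, −78 °C; ClP(O)(OEt)2; LDA (2.3 equiv), −78 °C → rt
Reagents that add atoms: none
Why: Negishi methyl ketone → terminal alkyne (kinetic enol phosphate, then elimination); the former ketone CH3 becomes C5.

**Step 3**
Reactants: 3
Product: 4, (1E,5R)-1-iodo-7,7-dimethoxy-2-methyl-5-(prop-1-en-2-yl)hept-1-ene
Conditions: Me3Al, Cp2ZrCl2 (cat.), H2O (1 equiv), CH2Cl2, −23 °C; I2, THF, −30 °C
Reagents that add atoms: trimethylaluminium, C[Al](C)C; iodine, II
Why: Negishi Zr-catalysed syn-carboalumination (Wipf low-temperature variant, to spare the acetal) puts Me on C4 and Al (then I, with retention) on C5, fixing the E-trisubstituted alkene.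

**Step 4**
Reactants: 5, (E)-3-methylpent-2-en-4-yn-1-ol
Product: 6, (E)-3-methylpenta-2,4-dien-1-ol
Conditions: H2 (1 atm), Lindlar Pd, quinoline, EtOAc, rt
Reagents that add atoms: none
Why: Lindlar semi-hydrogenation stops at the vinyl group and leaves the E-trisubstituted alkene untouched.

**Step 5**
Reactants: 6 and 4
Product: 7, (2E,6E,10R)-12,12-dimethoxy-3,7-dimethyl-10-(prop-1-en-2-yl)dodeca-2,6-dien-1-ol
Conditions: 6, 9-BBN (2.2 equiv), THF, 0 °C → rt; then aq. Cs2CO3, 4, Pd(dppf)Cl2, AsPh3, DMF, rt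
Reagents that add atoms: none
Why: B-alkyl Suzuki–Miyaura coupling: 9-BBN adds only at the terminal CH2 of the diene (C6), and sp3–sp2 coupling retains the E geometry of the vinyl iodide.

**Step 6**
Reactants: 7
Product: 8, (8R,9R)-8,9-epoxy alcohol of 7 (a 2,3-epoxygeraniol-type unit; C10–OH free)
Conditions: Ti(OiPr)4 (10 mol %), D-(−)-diethyl tartrate, t-BuOOH, 4 Å MS, CH2Cl2, −20 °C
Reagents that add atoms: tert-butyl hydroperoxide, CC(C)(C)OO
Why: Sharpless asymmetric epoxidation touches only the allylic-alcohol alkene; D-tartrate gives the (8R,9R) epoxide (the "2R,3R" sense known for geraniol).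

**Step 7**
Reactants: 8
Product: 9, (4R,5R,8R,9R)-4,5:8,9-bis-epoxide
Conditions: Shi ketone (D-fructose-derived, 0.3 equiv), Oxone, K2CO3, Bu4NHSO4, MeCN/DMM–buffer (pH 10.5), 0 °C
Reagents that add atoms: Oxone (KHSO5), [K+].[O-]S(=O)(=O)OO
Why: Shi epoxidation is much faster on the E-trisubstituted C4=C5 alkene than on the 1,1-disubstituted isopropenyl group; the D-fructose catalyst gives the (R,R) epoxide.

**Step 8**
Reactants: 9
Product: 10, 2,5-cis-THF (C5–O–C8) with C4 tertiary OH and terminal 9,10-epoxide, (1R,4R,5S,8R,9S); C13 still CH(OMe)2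
Conditions: 0.5 M NaOH, t-BuOH/H2O, rt → 40 °C
Reagents that add atoms: none
Why: Payne rearrangement (C10–O⁻ opens the 8,9-epoxide at C9 with inversion) frees the C8 tertiary alkoxide, which closes the THF by 5-exo-tet attack at C5 of the 4,5-epoxide (inversion); C4 and C8 keep their epoxide oxygens.

**Step 9**
Reactants: 10
Product: 11, homopropargylic alcohol (C9–OH; C10–C≡C–CH3)
Conditions: 1-propynyllithium (3 equiv), BF3·OEt2, THF, −78 °C
Reagents that add atoms: 1-propynyllithium, [Li]C#CC
Why: Yamaguchi alkynylation opens the epoxide at the terminal CH2 (C10), leaving C9 untouched and bringing in C11, C12 and the C12 methyl.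

**Step 10**
Reactants: 11
Product: 12, C9–OTBS ether of 11
Conditions: TBSCl, imidazole, DMAP (cat.), DMF, 40 °C
Reagents that add atoms: TBSCl, CC(C)(C)[Si](C)(C)Cl
Why: Silylation of the only secondary OH (tertiary C4–OH is inert); this differentiates C9–OH from C13–OH for the later acetylation.

**Step 11**
Reactants: 12
Product: 13, (11E)-12-iodo alkene (C10–CH=C(CH3)I)
Conditions: Cp2Zr(H)Cl (2.5 equiv), THF, 45 °C; I2, 0 °C
Reagents that add atoms: iodine, II
Why: Schwartz hydrozirconation–iodination: syn H–Zr addition, Zr equilibrates to the less hindered methyl-bearing carbon, and iodinolysis with retention gives the (E)-2-iodo-2-alkene.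

**Step 12**
Reactants: 13
Product: 14, aldehyde (C13 = CHO)
Conditions: PPTS, acetone/H2O, 50 °C
Reagents that add atoms: water, O
Why: Mild acetal hydrolysis (transacetalisation); the TBS ether, vinyl iodide, THF and isopropenyl group are stable.

**Step 13**
Reactants: 14
Product: 15, 14-membered (11E)-allylic alcohol, C13–OH as an epimer mixture
Conditions: CrCl2 (8 equiv), NiCl2 (cat.), DMSO/THF, 2 mM, rt
Reagents that add atoms: none
Why: Nozaki–Hiyama–Kishi macrocyclisation: the vinyl-Cr(III) species adds chemoselectively to the aldehyde (free tertiary OH tolerated) with retention of alkene geometry; C13 is corrected in steps 14–15.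

**Step 14**
Reactants: 15
Product: 16, macrocyclic (11E)-enone (C13=O)
Conditions: Dess–Martin periodinane, NaHCO3, CH2Cl2, rt
Reagents that add atoms: none
Why: Dess–Martin oxidation of the only oxidisable alcohol removes the C13 epimer mixture.

**Step 15**
Reactants: 16
Product: 17, (13R)-allylic alcohol
Conditions: (S)-2-methyl-CBS-oxazaborolidine, catecholborane, toluene, −78 °C
Reagents that add atoms: none
Why: Corey–Bakshi–Shibata reduction: the α-methyl-alkenyl group acts as the large substituent, so the (S)-catalyst gives the 13R alcohol; catecholborane avoids hydroboration of the isopropenyl group.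

**Step 16**
Reactants: 17
Product: 18, (11R,12R,13R)-11,12-epoxy-13-ol
Conditions: VO(acac)2 (5 mol %), t-BuOOH, CH2Cl2, 0 °C
Reagents that add atoms: tert-butyl hydroperoxide, CC(C)(C)OO
Why: Hydroxyl-directed vanadium epoxidation delivers oxygen syn to C13–OH through the A(1,2)-minimised (erythro) transition state, setting C12; only the allylic-alcohol alkene reacts.

**Step 17**
Reactants: 18
Product: 19, (12S,13R)-12,13-diol (C9–OTBS)
Conditions: LiEt3BH, THF, 0 °C → rt
Reagents that add atoms: none
Why: SN2 hydride opening at the less substituted C11; the C12–O bond is untouched, giving the tertiary carbinol (descriptor becomes 12S by CIP change only).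

**Step 18**
Reactants: 19
Product: 20, C13 acetate
Conditions: Ac2O, pyridine, DMAP (cat.), CH2Cl2, 0 °C → rt
Reagents that add atoms: acetic anhydride, CC(=O)OC(C)=O
Why: Acetylation of the only free secondary OH; the tertiary C4 and C12 alcohols do not react under these conditions.

**Step 19**
Reactants: 20
Product: 21, enal (C1–C(=CH2)CHO)
Conditions: SeO2 (cat.), t-BuOOH, CH2Cl2, rt; then MnO2
Reagents that add atoms: selenium dioxide, O=[Se]=O
Why: Riley allylic oxidation (ene / [2,3] shift) at the isopropenyl CH3 (CH3 preferred over the ring CH); MnO2 takes any allylic alcohol on to the enal.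

**Step 20**
Reactants: 21
Product: 22, acrylic acid (C9–OTBS)
Conditions: NaClO2, NaH2PO4, 2-methyl-2-butene, t-BuOH/H2O, rt
Reagents that add atoms: sodium chlorite, [Na+].[O-]Cl=O
Why: Pinnick oxidation of the enal to the acid without affecting the alkene, alcohols or acetate.

**Step 21**
Reactants: 22
Product: 23, target
Conditions: HF·pyridine, THF/pyridine, 0 °C → rt
Reagents that add atoms: none
Why: Acidic fluoride desilylation frees C9–OH; the acetate, THF, tertiary alcohols and acrylic acid are stable.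

## Compound list
1 | (R)-(+)-limonene | CC1=CC[C@@H](CC1)C(C)=C | starting material
2 | (5R)-7,7-dimethoxy-5-(prop-1-en-2-yl)heptan-2-one | C=C(C)[C@@H](CC(OC)OC)CCC(C)=O | intermediate
3 | (5R)-7,7-dimethoxy-5-(prop-1-en-2-yl)hept-1-yne | C=C(C)[C@@H](CC(OC)OC)CCC#C | intermediate
4 | (1E,5R)-1-iodo-7,7-dimethoxy-2-methyl-5-(prop-1-en-2-yl)hept-1-ene | C=C(C)[C@@H](CC(OC)OC)CC/C(C)=C/I | intermediate
5 | (E)-3-methylpent-2-en-4-yn-1-ol | C#C/C(C)=C/CO | starting material
6 | (E)-3-methylpenta-2,4-dien-1-ol | C=C/C(C)=C/CO | intermediate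
7 | (2E,6E,10R)-12,12-dimethoxy-3,7-dimethyl-10-(prop-1-en-2-yl)dodeca-2,6-dien-1-ol | C=C(C)[C@@H](CC(OC)OC)CC/C(C)=C/CC/C(C)=C/CO | intermediate
8 | (8R,9R)-8,9-epoxy alcohol of 7 | C=C(C)[C@@H](CC(OC)OC)CC/C(C)=C/CC[C@@]1(C)O[C@@H]1CO | intermediate
9 | (4R,5R,8R,9R)-4,5:8,9-bis-epoxy alcohol | C=C(C)[C@@H](CC(OC)OC)CC[C@@]1(C)O[C@@H]1CC[C@@]2(C)O[C@@H]2CO | intermediate
10 | cis-THF, C4–OH, terminal 9,10-epoxide (1R,4R,5S,8R,9S) | C=C(C)[C@@H](CC(OC)OC)CC[C@@](C)(O)[C@@H]1CC[C@@](C)(O1)[C@@H]2CO2 | intermediate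
11 | C9-ol with C10–C≡C–CH3 | C=C(C)[C@@H](CC(OC)OC)CC[C@@](C)(O)[C@@H]1CC[C@@](C)(O1)[C@@H](O)CC#CC | intermediate
12 | C9–OTBS ether of 11 | C=C(C)[C@@H](CC(OC)OC)CC[C@@](C)(O)[C@@H]1CC[C@@](C)(O1)[C@@H](O[Si](C)(C)C(C)(C)C)CC#CC | intermediate
13 | (11E)-12-iodo alkene, acetal | C=C(C)[C@@H](CC(OC)OC)CC[C@@](C)(O)[C@@H]1CC[C@@](C)(O1)[C@@H](O[Si](C)(C)C(C)(C)C)C/C=C(/I)C | intermediate
14 | (11E)-12-iodo alkene, C13 aldehyde | C=C(C)[C@@H](CC=O)CC[C@@](C)(O)[C@@H]1CC[C@@](C)(O1)[C@@H](O[Si](C)(C)C(C)(C)C)C/C=C(/I)C | intermediate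
15 | macrocyclic (11E)-allylic alcohol, C13 epimers | C=C(C)[C@@H]1CC[C@@](C)(O)[C@@H]2CC[C@@](C)(O2)[C@@H](O[Si](C)(C)C(C)(C)C)C/C=C(C)/C(O)C1 | intermediate
16 | macrocyclic (11E)-enone | C=C(C)[C@@H]1CC[C@@](C)(O)[C@@H]2CC[C@@](C)(O2)[C@@H](O[Si](C)(C)C(C)(C)C)C/C=C(C)/C(=O)C1 | intermediate
17 | (13R)-allylic alcohol | C=C(C)[C@@H]1CC[C@@](C)(O)[C@@H]2CC[C@@](C)(O2)[C@@H](O[Si](C)(C)C(C)(C)C)C/C=C(C)/[C@H](O)C1 | intermediate
18 | (11R,12R,13R)-11,12-epoxy-13-ol | C=C(C)[C@@H]1CC[C@@](C)(O)[C@@H]2CC[C@@](C)(O2)[C@@H](O[Si](C)(C)C(C)(C)C)C[C@H]3O[C@]3(C)[C@H](O)C1 | intermediate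
19 | (12S,13R)-diol, C9–OTBS | C=C(C)[C@@H]1CC[C@@](C)(O)[C@@H]2CC[C@@](C)(O2)[C@@H](O[Si](C)(C)C(C)(C)C)CC[C@](C)(O)[C@H](O)C1 | intermediate
20 | C13 acetate, C9–OTBS | C=C(C)[C@@H]1CC[C@@](C)(O)[C@@H]2CC[C@@](C)(O2)[C@@H](O[Si](C)(C)C(C)(C)C)CC[C@](C)(O)[C@H](OC(C)=O)C1 | intermediate
21 | enal | C=C(C=O)[C@@H]1CC[C@@](C)(O)[C@@H]2CC[C@@](C)(O2)[C@@H](O[Si](C)(C)C(C)(C)C)CC[C@](C)(O)[C@H](OC(C)=O)C1 | intermediate
22 | acrylic acid, C9–OTBS | C=C(C(=O)O)[C@@H]1CC[C@@](C)(O)[C@@H]2CC[C@@](C)(O2)[C@@H](O[Si](C)(C)C(C)(C)C)CC[C@](C)(O)[C@H](OC(C)=O)C1 | intermediate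
23 | target | C=C(C(=O)O)[C@@H]1CC[C@@](C)(O)[C@@H]2CC[C@@](C)(O2)[C@@H](O)CC[C@](C)(O)[C@H](OC(C)=O)C1 | target

## Summary
Total steps: 21. Longest linear sequence: 20 (steps 1–3 and 5–21, from limonene).

Steps most likely to fail, each with a fallback that changes the approach:
1. **Step 8 (Payne / 5-exo cascade).** The rearranged tertiary alkoxide is a minor equilibrium species and hydroxide can compete. Fallback: take C9 from the chiral pool instead. Add MeMgBr under chelation control to the vinyl ketone of isopropylidene glycerate, couple that tertiary vinyl carbinol to 4 by B-alkyl Suzuki, and Shi-epoxidise C4=C5 so the C8–OH closes the THF directly. Then convert the acetonide to the 9,10-epoxide (acid; TsCl; K2CO3).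
2. **Step 13 (NHK macrocyclisation to the 14-membered ring).** Fallback: close the ring at C10=C11 by intramolecular Horner–Wadsworth–Emmons instead (C10 aldehyde from the 9,10-epoxide; β-ketophosphonate at C11–C12 built on a protected C13 cyanohydrin). Follow with Stryker conjugate reduction and chelation-controlled MeMgBr addition to the C12 ketone.
3. **Step 16 (directed epoxidation in the macrocycle).** Ring conformation may override the acyclic A(1,2) model. Fallback: set C12/C13 before ring closure. Add isopropenyl-MgBr to the C13 aldehyde, oxidise and CBS-reduce, then run the VO(acac)2 epoxidation on the acyclic isopropenyl carbinol (well-precedented erythro selectivity). Close the ring at C10–C11 by sulfone-anion opening of the resulting 11,12-epoxide, then desulfonylate.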